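**Retrosynthetic overview**
- Feature: ring B (C5-C6-C7-C8-C9-C10) is a 2-hydroxycyclohexa-2,5-dienone. It is the keto tautomer of a 4-methylcatechol, and it cannot return to the arene because C5, para to the C8 oxygen, is quaternary. Ring B is therefore bought as creosol.
- Late disconnections: the C3-O ester (dienoic acid from (S)-2-methylbutan-1-ol and a phosphonocrotonate); the trans-diaxial C2/C3 diol from the α-epoxide of a C2=C3 alkene; a C9 bromine blocking group and the O7 methyl group, both removed late.
- Key disconnection C4-C5: the para carbon of the phenolate displaces an (R)-allylic chloride at the end of a Z-pentenyl tether on C10. This closes ring A and sets C4 and C5.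
- Tether: benzylic bromide plus (S)-but-3-yn-2-ol, Lindlar reduction, invertive chlorination. Arene: creosol formylated para to OMe and brominated ortho to OH before any alkene is present.
- Ring order: ring B (aromatic, purchased), then ring A (step 11).

Key step: step 11

Remark: eremophilane numbering is used for the bicycles and for the corresponding atoms of their precursors, β is the face that carries C14 and C15, and the two commercial chiral alcohols are taken as enantiopure.

**Route**

Step 1
Reactants: 1 creosol (2-methoxy-4-methylphenol)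
Product: 2 2-methoxy-4-methylphenyl acetate
Conditions: Ac2O, pyridine, CH2Cl2, rt
Reagents that add atoms: acetic anhydride, CC(=O)OC(C)=O
Why: Simple O-acylation turns the phenol oxygen into a weak donor, so that the methoxy group alone directs the next step.

Step 2
Reactants: 2 2-methoxy-4-methylphenyl acetate
Product: 4 5-formyl-2-methoxy-4-methylphenyl acetate, via alpha-chlorobenzyl methyl ether 3 (not isolated)
Conditions: Cl2CHOMe, TiCl4, CH2Cl2, -10 to 0 °C; then ice/H2O
Reagents that add atoms: dichloromethyl methyl ether, COC(Cl)Cl; water, O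
Why: Rieche formylation attacks the one position that is para to OMe and ortho to CH3 (future C10), because the site ortho to OAc is unactivated and the site between OMe and CH3 is crowded, and the quench hydrolyses 3 to the aldehyde.

Step 3
Reactants: 4 5-formyl-2-methoxy-4-methylphenyl acetate
Product: 5 5-hydroxy-4-methoxy-2-methylbenzaldehyde
Conditions: K2CO3 (0.2 equiv), MeOH, rt
Reagents that add atoms: none
Why: Base-catalysed methanolysis (transesterification) of the activated aryl acetate frees the phenol that must direct the bromination and leaves the aldehyde alone.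

Step 4
Reactants: 5 5-hydroxy-4-methoxy-2-methylbenzaldehyde
Product: 6 2-bromo-3-hydroxy-4-methoxy-6-methylbenzaldehyde
Conditions: Br2, NaOAc, AcOH, rt
Reagents that add atoms: bromine, BrBr
Why: In this electrophilic aromatic bromination the free OH directs, its para position holds CH3 and its other ortho position holds OMe, so bromine enters between OH and CHO (future C9) as in the conversion of isovanillin to 2-bromoisovanillin, and no alkene is yet present to compete.

Step 5
Reactants: 6 2-bromo-3-hydroxy-4-methoxy-6-methylbenzaldehyde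
Product: 7 2-bromo-4-methoxy-6-methyl-3-(triisopropylsilyloxy)benzaldehyde
Conditions: TIPSOTf, 2,6-lutidine, CH2Cl2, 0 °C
Reagents that add atoms: triisopropylsilyl triflate, CC(C)[Si](C(C)C)(C(C)C)OS(=O)(=O)C(F)(F)F
Why: O-silylation with the reactive triflate overcomes the Br/OMe flanks, and the bulky aryl TIPS ether tolerates hydride, carbonate and phosphine reagents yet falls to fluoride.

Step 6
Reactants: 7 2-bromo-4-methoxy-6-methyl-3-(triisopropylsilyloxy)benzaldehyde
Product: 8 [2-bromo-4-methoxy-6-methyl-3-(triisopropylsilyloxy)phenyl]methanol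
Conditions: NaBH4, MeOH/THF, 0 °C
Reagents that add atoms: none
Why: Borohydride reduction of the aldehyde leaves the aryl bromide and the silyl ether inert.

Step 7
Reactants: 8 [2-bromo-4-methoxy-6-methyl-3-(triisopropylsilyloxy)phenyl]methanol
Product: 9 [2-bromo-3-(bromomethyl)-6-methoxy-4-methylphenoxy]triisopropylsilane
Conditions: CBr4, PPh3, CH2Cl2, 0 °C
Reagents that add atoms: carbon tetrabromide, BrC(Br)(Br)Br
Why: The Appel reaction converts the primary benzylic alcohol under neutral conditions by SN2 attack of bromide on the alkoxyphosphonium ion.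

Step 8
Reactants: 9 [2-bromo-3-(bromomethyl)-6-methoxy-4-methylphenoxy]triisopropylsilane; 10 (S)-but-3-yn-2-ol
Product: 11 (S)-5-[2-bromo-4-methoxy-6-methyl-3-(triisopropylsilyloxy)phenyl]pent-3-yn-2-ol
Conditions: CuI (20 mol %), NaI (20 mol %), K2CO3, DMF, rt
Reagents that add atoms: none
Why: In this copper(I)-catalysed alkynylation of a benzylic halide the copper acetylide displaces the benzylic bromide, while the free secondary OH, the aryl bromide and the carbinol stereocentre stay untouched at room temperature.

Step 9
Reactants: 11 (S)-5-[2-bromo-4-methoxy-6-methyl-3-(triisopropylsilyloxy)phenyl]pent-3-yn-2-ol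
Product: 12 (2S,3Z)-5-[2-bromo-4-methoxy-6-methyl-3-(triisopropylsilyloxy)phenyl]pent-3-en-2-ol
Conditions: H2 (1 atm), Lindlar catalyst, quinoline, EtOAc, rt
Reagents that add atoms: none
Why: Lindlar semihydrogenation adds H2 syn and stops at the Z-alkene, and the quinoline-poisoned catalyst spares the aryl C-Br and allylic C-O bonds.

Step 10
Reactants: 12 (2S,3Z)-5-[2-bromo-4-methoxy-6-methyl-3-(triisopropylsilyloxy)phenyl]pent-3-en-2-ol
Product: 13 {2-bromo-3-[(2Z,4R)-4-chloropent-2-en-1-yl]-6-methoxy-4-methylphenoxy}triisopropylsilane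
Conditions: PPh3, hexachloroacetone, CH2Cl2, 0 °C
Reagents that add atoms: hexachloroacetone, ClC(Cl)(Cl)C(=O)C(Cl)(Cl)Cl
Why: In this Appel-type chlorination chloride attacks the alkoxyphosphonium ion in a fast, cold SN2 step, which for secondary allylic alcohols is known to go with inversion and little allylic transposition or Z/E leakage, and the silylated phenol cannot interfere.

Step 11
Reactants: 13 {2-bromo-3-[(2Z,4R)-4-chloropent-2-en-1-yl]-6-methoxy-4-methylphenoxy}triisopropylsilane
Product: 15 (4S,5S)-9-bromo-7-methoxy-11,12,13-trinoreremophila-2,6,9-trien-8-one, via tetrabutylammonium phenolate 14 (not isolated)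
Conditions: TBAF (1.0 equiv), THF (0.005 M), -40 °C to rt
Reagents that add atoms: none
Why: Fluoride removes the silyl group in the cold, and phenolate 14 then attacks the backside of the C4-Cl bond through its para carbon C5, an intramolecular SN2 C-alkylation whose closest known type is the base-induced cyclisation of haloalkyl- or sulfonyloxyalkyl-phenols to 4,4-disubstituted cyclohexa-2,5-dienones (alkylative dearomatisation). Ring A closes 6-exo-tet (C5, C10, C1, C2, C3, C4 in the ring, chloride outside), and the methyl on C5 forbids re-aromatisation, so the cross-conjugated dienone is the end point. C4 is set by inversion of the (R)-chloride, and C5 is set by allylic 1,3-strain in the Z-alkene, which holds H4 inside (towards C1 and over the arene) and C14 outside, so that with chloride anti to C5 only one arene face is reachable and C15 ends cis to a pseudo-equatorial C14. The step needs C5 to win over C9, which lies at the same distance: bromine drains electron density from C9, removes the re-aromatising exit and would end on a quaternary carbon of the less stable linear dienone, whereas C5 carries the larger phenolate coefficient and a donating methyl. SN2' attack at C2 would need a four-membered ring and intramolecular O-alkylation a meta-bridged eight-membered ring, and intermolecular O-alkylation is held down by dilution and by the Br/OMe flanks of the oxygen. One equivalent of fluoride, a weakly basic phenolate and a solvent of low polarity disfavour 1,4-elimination of HCl through the doubly activated C1 hydrogens and ionisation that would erode C4.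

Step 12
Reactants: 15 (4S,5S)-9-bromo-7-methoxy-11,12,13-trinoreremophila-2,6,9-trien-8-one
Product: 16 (2R,3S,4R,5S)-9-bromo-2α,3α-epoxy-7-methoxy-11,12,13-trinoreremophila-6,9-dien-8-one
Conditions: mCPBA (1.1 equiv), CH2Cl2, 0 °C
Reagents that add atoms: meta-chloroperoxybenzoic acid, OOC(=O)c1cccc(Cl)c1
Why: Prilezhaev epoxidation picks the isolated cis-alkene over the electron-poor bromodienone and the carbonyl-deactivated enol ether, the axial C15 methyl shields the β face so oxygen arrives from the α face as in steroidal 2-enes, and bromine is kept here because a Pd-H debromination of 15 could move the skipped alkene into conjugation.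

Step 13
Reactants: 16 (2R,3S,4R,5S)-9-bromo-2α,3α-epoxy-7-methoxy-11,12,13-trinoreremophila-6,9-dien-8-one
Product: 17 (2R,3R,4R,5S)-9-bromo-2α,3β-dihydroxy-7-methoxy-11,12,13-trinoreremophila-6,9-dien-8-one
Conditions: HClO4 (cat.), THF/H2O 3:1, rt
Reagents that add atoms: water, O
Why: Acid-catalysed epoxide hydrolysis follows the Fürst-Plattner rule, since planar ring B locks ring A with C15 axial and water therefore opens the protonated epoxide at C3 from the β face through the chair-like transition state, giving the trans-diaxial diol (inversion at C3, retention at C2).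

Step 14
Reactants: 17 (2R,3R,4R,5S)-9-bromo-2α,3β-dihydroxy-7-methoxy-11,12,13-trinoreremophila-6,9-dien-8-one
Product: 18 (2R,3R,4R,5S)-2α,3β-dihydroxy-7-methoxy-11,12,13-trinoreremophila-6,9-dien-8-one
Conditions: Pd(PPh3)4 (5 mol %), HCO2H, Et3N, DMF, 60 °C
Reagents that add atoms: none
Why: In this palladium-catalysed formate hydrodehalogenation Pd(0) inserts into the activated α-bromoenone C9-Br bond, formate delivers hydride by decarboxylation and reductive elimination gives C9-H, with no isomerisable alkene left and no stereocentre involved.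

Step 15
Reactants: 18 (2R,3R,4R,5S)-2α,3β-dihydroxy-7-methoxy-11,12,13-trinoreremophila-6,9-dien-8-one
Product: 19 2α-(tert-butyldimethylsilyloxy)-3β-hydroxy-7-methoxy-11,12,13-trinoreremophila-6,9-dien-8-one
Conditions: TBSCl (1.1 equiv), imidazole, DMF, 0 °C to rt
Reagents that add atoms: tert-butyldimethylsilyl chloride, CC(C)(C)[Si](C)(C)Cl
Why: Sterically controlled monosilylation should take O2, because O3 is syn-axial to C15 and adjacent to C4-CH3 while O2 faces only hydrogens, and the anti arrangement of the two oxygens blocks silyl migration.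

Step 16
Reactants: 20 (S)-2-methylbutan-1-ol
Product: 21 (S)-2-methylbutanal
Conditions: TEMPO (1 mol %), KBr (10 mol %), aq NaOCl, NaHCO3, CH2Cl2, 0 °C
Reagents that add atoms: none
Why: The Anelli TEMPO/bleach oxidation stops at the aldehyde and is cold, fast and buffered enough that the α-stereocentre should not epimerise.

Step 17
Reactants: 21 (S)-2-methylbutanal; 22 triethyl 4-phosphonocrotonate
Product: 24 ethyl (2E,4E,6S)-6-methylocta-2,4-dienoate, via lithiated phosphonate 23 (not isolated)
Conditions: LiHMDS, THF, -78 °C; then 21, -78 to 0 °C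
Reagents that add atoms: none
Why: In this vinylogous Horner-Wadsworth-Emmons olefination the stabilised anion 23 adds through the carbon next to phosphorus and loses phosphate to give the new E-alkene, the crotonate E-alkene is retained and the cold addition spares the α-stereocentre.

Step 18
Reactants: 24 ethyl (2E,4E,6S)-6-methylocta-2,4-dienoate
Product: 26 (2E,4E,6S)-6-methylocta-2,4-dienoic acid, via lithium dienoate 25 (not isolated)
Conditions: LiOH, THF/MeOH/H2O, rt; then 1 M HCl
Reagents that add atoms: lithium hydroxide, [Li+].[OH-]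
Why: Saponification of the unhindered ethyl ester leaves the E,E-diene and the remote C6 stereocentre untouched at room temperature.

Step 19
Reactants: 19 2α-(tert-butyldimethylsilyloxy)-3β-hydroxy-7-methoxy-11,12,13-trinoreremophila-6,9-dien-8-one; 26 (2E,4E,6S)-6-methylocta-2,4-dienoic acid
Product: 28 2α-(tert-butyldimethylsilyloxy)-7-methoxy-8-oxo-11,12,13-trinoreremophila-6,9-dien-3β-yl (2E,4E,6S)-6-methylocta-2,4-dienoate, via mixed Yamaguchi anhydride 27 (not isolated)
Conditions: 2,4,6-trichlorobenzoyl chloride, Et3N, toluene, rt; then 19, DMAP, rt to 40 °C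
Reagents that add atoms: none
Why: In the Yamaguchi esterification DMAP attacks the less hindered dienoyl carbonyl of 27 and the acylpyridinium ion is reactive enough for the hindered axial 3β-OH, whose configuration is kept because only its O-H bond is broken.

Step 20
Reactants: 28 2α-(tert-butyldimethylsilyloxy)-7-methoxy-8-oxo-11,12,13-trinoreremophila-6,9-dien-3β-yl (2E,4E,6S)-6-methylocta-2,4-dienoate
Product: 30 2α-(tert-butyldimethylsilyloxy)-7-hydroxy-8-oxo-11,12,13-trinoreremophila-6,9-dien-3β-yl (2E,4E,6S)-6-methylocta-2,4-dienoate, via dichloroboron enolate 29 (not isolated)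
Conditions: BCl3 (3 equiv), CH2Cl2, -78 to -20 °C; then H2O
Reagents that add atoms: none
Why: In this chelation-assisted Lewis acid ether cleavage boron bridges the C8 carbonyl and the C7 methoxy oxygen and chloride removes the methyl group by SN2, as known for diosphenol methyl ethers and 3-methoxychromones, at a temperature at which the secondary ester should persist, and partial loss of TBS would do no harm.

Step 21
Reactants: 30 2α-(tert-butyldimethylsilyloxy)-7-hydroxy-8-oxo-11,12,13-trinoreremophila-6,9-dien-3β-yl (2E,4E,6S)-6-methylocta-2,4-dienoate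
Product: 31 septeremophilane G
Conditions: HF·pyridine, pyridine, THF, 0 °C to rt
Reagents that add atoms: none
Why: Buffered fluoride desilylation frees the 2α-OH without acyl migration (O2 and O3 are anti) and without vinylogous β-elimination of the C2 oxygen.

**Compound list**
1 | creosol (2-methoxy-4-methylphenol) | COc1cc(C)ccc1O | starting material
2 | 2-methoxy-4-methylphenyl acetate | COc1cc(C)ccc1OC(C)=O | intermediate
3 | 5-[chloro(methoxy)methyl]-2-methoxy-4-methylphenyl acetate (not isolated) | COc1cc(C)c(C(Cl)OC)cc1OC(C)=O | intermediate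
4 | 5-formyl-2-methoxy-4-methylphenyl acetate | COc1cc(C)c(C=O)cc1OC(C)=O | intermediate
5 | 5-hydroxy-4-methoxy-2-methylbenzaldehyde | COc1cc(C)c(C=O)cc1O | intermediate
6 | 2-bromo-3-hydroxy-4-methoxy-6-methylbenzaldehyde | COc1cc(C)c(C=O)c(Br)c1O | intermediate
7 | 2-bromo-4-methoxy-6-methyl-3-(triisopropylsilyloxy)benzaldehyde | COc1cc(C)c(C=O)c(Br)c1O[Si](C(C)C)(C(C)C)C(C)C | intermediate
8 | [2-bromo-4-methoxy-6-methyl-3-(triisopropylsilyloxy)phenyl]methanol | COc1cc(C)c(CO)c(Br)c1O[Si](C(C)C)(C(C)C)C(C)C | intermediate
9 | [2-bromo-3-(bromomethyl)-6-methoxy-4-methylphenoxy]triisopropylsilane | COc1cc(C)c(CBr)c(Br)c1O[Si](C(C)C)(C(C)C)C(C)C | intermediate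
10 | (S)-but-3-yn-2-ol | C[C@H](O)C#C | starting material
11 | (S)-5-[2-bromo-4-methoxy-6-methyl-3-(triisopropylsilyloxy)phenyl]pent-3-yn-2-ol | C[C@H](O)C#CCc1c(Br)c(O[Si](C(C)C)(C(C)C)C(C)C)c(OC)cc1C | intermediate
12 | (2S,3Z)-5-[2-bromo-4-methoxy-6-methyl-3-(triisopropylsilyloxy)phenyl]pent-3-en-2-ol | C[C@H](O)/C=C\Cc1c(Br)c(O[Si](C(C)C)(C(C)C)C(C)C)c(OC)cc1C | intermediate
13 | {2-bromo-3-[(2Z,4R)-4-chloropent-2-en-1-yl]-6-methoxy-4-methylphenoxy}triisopropylsilane (key-step precursor, O-TIPS form) | C[C@@H](Cl)/C=C\Cc1c(Br)c(O[Si](C(C)C)(C(C)C)C(C)C)c(OC)cc1C | intermediate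
14 | tetrabutylammonium 2-bromo-3-[(2Z,4R)-4-chloropent-2-en-1-yl]-6-methoxy-4-methylphenolate (not isolated) | C[C@@H](Cl)/C=C\Cc1c(Br)c([O-])c(OC)cc1C.CCCC[N+](CCCC)(CCCC)CCCC | intermediate
15 | (4S,5S)-9-bromo-7-methoxy-11,12,13-trinoreremophila-2,6,9-trien-8-one, that is (4aS,5S)-1-bromo-3-methoxy-4a,5-dimethyl-5,8-dihydronaphthalen-2(4aH)-one | C1=CCC2=C(Br)C(=O)C(OC)=C[C@]2(C)[C@H]1C | intermediate
16 | (2R,3S,4R,5S)-9-bromo-2α,3α-epoxy-7-methoxy-11,12,13-trinoreremophila-6,9-dien-8-one | O1[C@@H]2[C@H]1CC3=C(Br)C(=O)C(OC)=C[C@]3(C)[C@H]2C | intermediate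
17 | (2R,3R,4R,5S)-9-bromo-2α,3β-dihydroxy-7-methoxy-11,12,13-trinoreremophila-6,9-dien-8-one | O[C@H]1[C@H](O)CC2=C(Br)C(=O)C(OC)=C[C@]2(C)[C@H]1C | intermediate
18 | (2R,3R,4R,5S)-2α,3β-dihydroxy-7-methoxy-11,12,13-trinoreremophila-6,9-dien-8-one | O[C@H]1[C@H](O)CC2=CC(=O)C(OC)=C[C@]2(C)[C@H]1C | intermediate
19 | 2α-(tert-butyldimethylsilyloxy)-3β-hydroxy-7-methoxy-11,12,13-trinoreremophila-6,9-dien-8-one | O[C@H]1[C@H](O[Si](C)(C)C(C)(C)C)CC2=CC(=O)C(OC)=C[C@]2(C)[C@H]1C | intermediate
20 | (S)-2-methylbutan-1-ol | CC[C@H](C)CO | starting material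
21 | (S)-2-methylbutanal | CC[C@H](C)C=O | intermediate
22 | triethyl 4-phosphonocrotonate | CCOC(=O)/C=C/CP(=O)(OCC)OCC | starting material
23 | lithium salt of the triethyl 4-phosphonocrotonate carbanion (not isolated) | [Li+].CCOC(=O)/C=C/[CH-]P(=O)(OCC)OCC | intermediate
24 | ethyl (2E,4E,6S)-6-methylocta-2,4-dienoate | CC[C@H](C)/C=C/C=C/C(=O)OCC | intermediate
25 | lithium (2E,4E,6S)-6-methylocta-2,4-dienoate (not isolated) | CC[C@H](C)/C=C/C=C/C(=O)[O-].[Li+] | intermediate
26 | (2E,4E,6S)-6-methylocta-2,4-dienoic acid | CC[C@H](C)/C=C/C=C/C(=O)O | intermediate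
27 | (2E,4E,6S)-6-methylocta-2,4-dienoic 2,4,6-trichlorobenzoic anhydride (not isolated) | CC[C@H](C)/C=C/C=C/C(=O)OC(=O)c1c(Cl)cc(Cl)cc1Cl | intermediate
28 | 2α-(tert-butyldimethylsilyloxy)-7-methoxy-8-oxo-11,12,13-trinoreremophila-6,9-dien-3β-yl (2E,4E,6S)-6-methylocta-2,4-dienoate | CC[C@H](C)/C=C/C=C/C(=O)O[C@H]1[C@H](O[Si](C)(C)C(C)(C)C)CC2=CC(=O)C(OC)=C[C@]2(C)[C@H]1C | intermediate
29 | 7-O-dichloroboryl enolate of 30 (not isolated) | CC[C@H](C)/C=C/C=C/C(=O)O[C@H]1[C@H](O[Si](C)(C)C(C)(C)C)CC2=CC(=O)C(OB(Cl)Cl)=C[C@]2(C)[C@H]1C | intermediate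
30 | 2α-(tert-butyldimethylsilyloxy)-7-hydroxy-8-oxo-11,12,13-trinoreremophila-6,9-dien-3β-yl (2E,4E,6S)-6-methylocta-2,4-dienoate | CC[C@H](C)/C=C/C=C/C(=O)O[C@H]1[C@H](O[Si](C)(C)C(C)(C)C)CC2=CC(=O)C(O)=C[C@]2(C)[C@H]1C | intermediate
31 | septeremophilane G, (2R,3R,4R,5S)-2α,7-dihydroxy-8-oxo-11,12,13-trinoreremophila-6,9-dien-3β-yl (2E,4E,6S)-6-methylocta-2,4-dienoate | CC[C@H](C)/C=C/C=C/C(=O)O[C@H]1[C@H](O)CC2=CC(=O)C(O)=C[C@]2(C)[C@H]1C | target

**Step count**
Total step count: 21. Longest linear sequence: 18 steps (steps 1 to 15, then 19 to 21). The acid 26 is made in a three-step side branch (steps 16 to 18).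

**Steps most likely to fail**

1. Step 11 (key step).
- What may go wrong: attack through the ortho carbon C9 instead of C5; ionisation or chloride exchange at C4 with loss of stereochemical information; 1,4-elimination of HCl through the C1 hydrogens; oligomerisation by intermolecular O-alkylation.
- Fallback: the same C4-C5 bond is made by palladium-catalysed intramolecular allylic dearomatisation instead of a direct SN2 displacement.
- It sets out from 12. Treatment with ClCO2Me and pyridine (CH2Cl2, 0 °C) gives the (S,Z)-allylic methyl carbonate F1. Buffered desilylation (TBAF/AcOH, THF, 0 °C) gives the phenol carbonate F2.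
- Pd2(dba)3·CHCl3 and PPh3 (THF, rt, dilute) ionise the carbonate with inversion. The methoxide set free deprotonates the phenol, and C5 attacks the π-allyl complex anti to palladium.
- The net retention from the (S)-carbinol gives the same C4 configuration as the double inversion through the chloride. The carbonate should ionise well before either C-Br bond inserts at room temperature. The fallback returns to the route at 15.

2. Step 10.
- What may go wrong: allylic transposition (SN2'), partial retention through an ion pair, or Z to E isomerisation during chlorination of the secondary Z-allylic alcohol.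
- Fallback: the C-Cl bond is made before the alkene exists.
- It sets out from 11. MsCl and Et3N (CH2Cl2, -20 °C) give the propargylic mesylate F3. LiCl in DMF (0 °C to rt) displaces it by SN2 with inversion and gives the (R)-propargylic chloride F4.
- Lindlar semihydrogenation (H2, quinoline, EtOAc) of F4 then gives the Z-allylic chloride. The fallback returns to the route at 13.

3. Step 20.
- What may go wrong: Lewis acid induced dienone-phenol rearrangement, or attack on the dienoate ester, during the late ether cleavage.
- Fallback: the methyl group is removed before the ester is attached, and the enol is carried as a silyl ether.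
- It sets out from 18. BCl3, which can now be used more forcefully because no ester or silyl ether is present, followed by aqueous work-up gives the 2α,3β,7-triol F5.
- TBSCl (2.2 equiv) and imidazole silylate the acidic enol O7 and the accessible O2 and give the bis-silyl ether F6. Yamaguchi acylation of the remaining 3β-OH with 26 (through 27) gives the bis-silylated ester F7.
- One global desilylation with HF·pyridine brings the fallback back to the route at 31.

**Further compounds**
F1 | step 11 | methyl (2S,3Z)-5-[2-bromo-4-methoxy-6-methyl-3-(triisopropylsilyloxy)phenyl]pent-3-en-2-yl carbonate | C[C@H](OC(=O)OC)/C=C\Cc1c(Br)c(O[Si](C(C)C)(C(C)C)C(C)C)c(OC)cc1C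
F2 | step 11 | methyl (2S,3Z)-5-(2-bromo-3-hydroxy-4-methoxy-6-methylphenyl)pent-3-en-2-yl carbonate | C[C@H](OC(=O)OC)/C=C\Cc1c(Br)c(O)c(OC)cc1C
F3 | step 10 | (2S)-5-[2-bromo-4-methoxy-6-methyl-3-(triisopropylsilyloxy)phenyl]pent-3-yn-2-yl methanesulfonate | C[C@H](OS(C)(=O)=O)C#CCc1c(Br)c(O[Si](C(C)C)(C(C)C)C(C)C)c(OC)cc1C
F4 | step 10 | {2-bromo-3-[(4R)-4-chloropent-2-yn-1-yl]-6-methoxy-4-methylphenoxy}triisopropylsilane | C[C@@H](Cl)C#CCc1c(Br)c(O[Si](C(C)C)(C(C)C)C(C)C)c(OC)cc1C
F5 | step 20 | (2R,3R,4R,5S)-2α,3β,7-trihydroxy-11,12,13-trinoreremophila-6,9-dien-8-one | O[C@H]1[C@H](O)CC2=CC(=O)C(O)=C[C@]2(C)[C@H]1C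
F6 | step 20 | 2α,7-bis(tert-butyldimethylsilyloxy)-3β-hydroxy-11,12,13-trinoreremophila-6,9-dien-8-one | O[C@H]1[C@H](O[Si](C)(C)C(C)(C)C)CC2=CC(=O)C(O[Si](C)(C)C(C)(C)C)=C[C@]2(C)[C@H]1C
F7 | step 20 | 2α,7-bis(tert-butyldimethylsilyloxy)-8-oxo-11,12,13-trinoreremophila-6,9-dien-3β-yl (2E,4E,6S)-6-methylocta-2,4-dienoate | CC[C@H](C)/C=C/C=C/C(=O)O[C@H]1[C@H](O[Si](C)(C)C(C)(C)C)CC2=CC(=O)C(O[Si](C)(C)C(C)(C)C)=C[C@]2(C)[C@H]1C
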